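**Plan**

- Retrosynthetic cuts: (i) the C2–C3 and C4–C5 bonds of the oxolan-2-one, both in one operation; (ii) the C–C bond between the side-chain carbinol carbon and its propargylic CH2; (iii) the allylic ether C–O bond between the neryl and p-coumaryl parts, after allylic C–H oxidation of the E-methyl group of the neryl unit.
- Enabling feature: in the α-alkylidene-γ-butyrolactone the ring oxygen O1 lies between the carbonyl carbon C2 and the allylic, oxygen-bearing C5 (which carries the 2-methylprop-1-enyl group). C5 is vicinal to the acetoxy carbon C4, and C3 bears an exocyclic E alkene. O1, C2 and C5 can therefore arrive as the enol carbonate of a tertiary allylboronate, C4 as the aldehyde carbon of an ynal and C3 as its alkyne carbon.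
- Forward order: Williamson ether, SeO2/MnO2 to the enal, propargylation, silylation and formylation give the ynal; the boronate is made from prenal in three steps; a one-flask allylboration/titanium-mediated acyl substitution closes the only ring made in the route; acetylation and desilylation finish.
- Stereochemistry: the side-chain carbinol (R) and C4 (S) come from chiral phosphoric acid catalysis. C5 (R) is relayed from C4 through the chair allylboration transition state of the E enol carbonate (anti). The exocyclic E alkene comes from syn addition across the alkyne. The 2Z alkene is bought with nerol; the other alkenes come from methyl p-coumarate and the E-selective SeO2 oxidation.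

Key step: step 13

Remark: (R)-TRIP is assumed to direct Re-face attack on both aldehydes, by analogy with simple aldehydes; the enantiomeric acid would be used if the opposite sense were found. Lactone atoms are numbered O1, C2 (C=O), C3, C4 (OAc), C5.

**Route**

Step 1
Reactants: 1 methyl (E)-3-(4-hydroxyphenyl)prop-2-enoate
Product: 2 methyl (E)-3-[4-(triisopropylsilyloxy)phenyl]prop-2-enoate
Conditions: TIPSCl, imidazole, DMF, rt
Reagents that add atoms: chlorotriisopropylsilane, CC(C)[Si](Cl)(C(C)C)C(C)C
Why: Imidazole-mediated O-silylation masks the acidic phenol as a hindered aryl silyl ether that should survive the later anionic steps.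

Step 2
Reactants: 2 methyl (E)-3-[4-(triisopropylsilyloxy)phenyl]prop-2-enoate
Product: 3 (E)-3-[4-(triisopropylsilyloxy)phenyl]prop-2-en-1-ol
Conditions: DIBAL-H (2.2 equiv), CH2Cl2, −78 °C; Rochelle salt work-up
Reagents that add atoms: none
Why: DIBAL-H reduces the conjugated ester to the allylic alcohol by 1,2-hydride delivery and leaves the E alkene untouched.

Step 3
Reactants: 4 nerol, (2Z)-3,7-dimethylocta-2,6-dien-1-ol
Product: 5 neryl chloride, (2Z)-1-chloro-3,7-dimethylocta-2,6-diene
Conditions: NCS, Me2S, CH2Cl2, −40 → 0 °C
Reagents that add atoms: N-chlorosuccinimide, O=C1CCC(=O)N1Cl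
Why: Corey–Kim chlorination displaces an alkoxysulfonium ion by chloride in an SN2 step at the primary allylic carbon, so the 2Z geometry should be kept.

Step 4
Reactants: 3 (E)-3-[4-(triisopropylsilyloxy)phenyl]prop-2-en-1-ol; 5 neryl chloride
Product: 6 neryl (E)-4-(triisopropylsilyloxy)cinnamyl ether
Conditions: NaH, Bu4NI (cat.), THF, 0 °C → rt
Reagents that add atoms: none
Why: Williamson ether synthesis; the sodium alkoxide of 3 should displace the primary allylic chloride by SN2 with both alkene geometries kept.

Step 5
Reactants: 6 neryl (E)-4-(triisopropylsilyloxy)cinnamyl ether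
Product: 7 (2E,6Z)-8-{[(E)-3-(4-triisopropylsilyloxyphenyl)prop-2-enyl]oxy}-2,6-dimethylocta-2,6-dien-1-ol
Conditions: SeO2 (cat.), t-BuOOH, salicylic acid (cat.), CH2Cl2, 0 °C → rt
Reagents that add atoms: selenium dioxide (catalytic oxygen carrier), O=[Se]=O; tert-butyl hydroperoxide, CC(C)(C)OO
Why: Selenium dioxide allylic oxidation (ene reaction, then [2,3]-shift) should attack the most electron-rich trisubstituted alkene and, by its usual preference, oxidise the E-methyl group to the (2E)-allylic alcohol.

Step 6
Reactants: 7 (2E,6Z)-allylic alcohol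
Product: 8 (2E,6Z)-8-{[(E)-3-(4-triisopropylsilyloxyphenyl)prop-2-enyl]oxy}-2,6-dimethylocta-2,6-dienal
Conditions: activated MnO2, CH2Cl2, rt
Reagents that add atoms: none
Why: Activated MnO2 oxidises allylic alcohols selectively to enals without alkene isomerisation.

Step 7
Reactants: 8 (2E,6Z)-dienal; 9 allenylboronic acid pinacol ester
Product: 11 (4R,5E,9Z)-11-{[(E)-3-(4-triisopropylsilyloxyphenyl)prop-2-enyl]oxy}-5,9-dimethylundeca-5,9-dien-1-yn-4-ol, via pinacol borate ester 10 (not isolated)
Conditions: (R)-TRIP (10 mol %), 4 Å MS, toluene, 0 °C; aqueous triethanolamine work-up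
Reagents that add atoms: none
Why: Chiral phosphoric acid-catalysed propargylation runs through a six-membered SE2′ transition state in which the acid should direct the allenylboronate to the Re face of the enal, setting the R carbinol centre.

Step 8
Reactants: 11 (4R)-homopropargylic alcohol
Product: 12 triethylsilyl ether of 11
Conditions: TESCl, imidazole, DMF, 0 °C
Reagents that add atoms: chlorotriethylsilane, CC[Si](Cl)(CC)CC
Why: Silylation protects the secondary allylic alcohol against the organolithium and titanium steps.

Step 9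
Reactants: 12 triethylsilyl ether of 11
Product: 14 (5R,6E,10Z)-12-{[(E)-3-(4-triisopropylsilyloxyphenyl)prop-2-enyl]oxy}-6,10-dimethyl-5-(triethylsilyloxy)dodeca-6,10-dien-2-ynal, via lithium acetylide 13 (not isolated)
Conditions: n-BuLi (1.05 equiv), THF, −78 °C; then DMF, −78 → 0 °C; inverse quench into aq. KH2PO4
Reagents that add atoms: N,N-dimethylformamide, CN(C)C=O
Why: The terminal alkyne is by far the most acidic site, and formylation of the acetylide with DMF should give the ynal after a buffered quench.

Step 10
Reactants: 15 prenal, 3-methylbut-2-enal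
Product: 16 3-methylbut-2-ene-1,1-diyl diacetate
Conditions: Ac2O, FeCl3 (cat.), 0 °C → rt
Reagents that add atoms: acetic anhydride, CC(=O)OC(C)=O
Why: Lewis acid-catalysed acylal formation adds acetic anhydride across the aldehyde C=O.

Step 11
Reactants: 16 3-methylbut-2-ene-1,1-diyl diacetate
Product: 17 (E)-3-methyl-3-(4,4,5,5-tetramethyl-1,3,2-dioxaborolan-2-yl)but-1-enyl acetate
Conditions: B2pin2 (1.1 equiv), CuCl/Xantphos/KOt-Bu (5 mol % each), THF, 0 °C → rt
Reagents that add atoms: bis(pinacolato)diboron, CC1(C)OB(OC1(C)C)B1OC(C)(C)C(C)(C)O1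
Why: Proposed new method: an LCu–Bpin species should add across the trisubstituted alkene with boron at the CMe2 carbon and copper next to the acylal carbon, anti β-acetoxy elimination should then give the allylboronate with the retained acetoxy group turned away from the new quaternary carbon (E enol acetate), and Cu–OAc is returned to Cu–Bpin by B2pin2; the closest known reaction types are the Cu(I)-catalysed γ-selective boryl substitution of allylic carbonates and of α,β-unsaturated acetals.

Step 12
Reactants: 17 (E)-γ-acetoxy allylboronate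
Product: 19 methyl (E)-3-methyl-3-(4,4,5,5-tetramethyl-1,3,2-dioxaborolan-2-yl)but-1-enyl carbonate, via potassium E-enolate 18 (not isolated)
Conditions: KOt-Bu (1.0 equiv), THF, −78 °C; then ClCO2Me, −78 → −40 °C
Reagents that add atoms: methyl chloroformate, COC(=O)Cl
Why: tert-Butoxide should cleave the enol acetate to the potassium E-enolate, which cannot isomerise without a proton source and is acylated on oxygen by the hard chloroformate (enolate O-acylation), so the E geometry should be kept.

Step 13
Reactants: 14 silyl-protected ynal; 19 (E)-γ-(methoxycarbonyloxy) allylboronate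
Product: 21 (3E,4S,5R)-4-hydroxy-5-(2-methylprop-1-enyl)-3-[(3R,4E,8Z)-10-{[(E)-3-(4-triisopropylsilyloxyphenyl)prop-2-enyl]oxy}-4,8-dimethyl-3-(triethylsilyloxy)deca-4,8-dienylidene]oxolan-2-one, via homopropargylic pinacol borate 20 (not isolated)
Conditions: (R)-TRIP (10 mol %), 4 Å MS, toluene, −30 → 0 °C; then Ti(Oi-Pr)4 (2 equiv), i-PrMgCl (4 equiv), Et2O, −78 → −40 °C; then aq. NH4Cl
Reagents that add atoms: none
Why: Proposed new method: the phosphoric acid-activated tertiary (E)-γ-(methoxycarbonyloxy)allylboronate should add through its oxygen-bearing γ-carbon to the Re face of the ynal in a closed chair transition state (C4–C5 bond), leaving O4 masked as the pinacol borate 20; Ti(Oi-Pr)4/2 i-PrMgCl then gives a titanium(II)–propene complex that exchanges onto the alkyne, and the titanacyclopropene carbon next to C4 attacks the carbonate carbonyl with loss of methoxide (C2–C3 bond), the remaining alkenyl–titanium bond being protonated on work-up. The closest known reaction types are the chiral phosphoric acid-catalysed allylboration of aldehydes with γ-alkoxyallyl pinacolboronates and the titanium(II)-mediated intramolecular nucleophilic acyl substitution of homopropargyl carbonates to α-alkylidene-γ-butyrolactones; new is their union in one flask with the borate as the only protection of O4, which should hold if the Grignard reagent is taken up by Ti(Oi-Pr)4 at −78 °C faster than it attacks the hindered borate. The lactone closes by 5-exo-trig acyl substitution; the 6-endo mode would need a trans alkene in the ring and is excluded. C4 is set by the catalyst, C5 is relayed from it by the chair transition state in which the E enol carbonate places its oxygen equatorial (anti diol), and the E exocyclic alkene follows from syn delivery of titanium and acyl carbon across the alkyne, so that the new vinyl hydrogen ends cis to the carbonyl group. The step needs attack through the oxygen-bearing allyl terminus, secured by the tertiary pinacol boronate that cannot undergo a 1,3-boryl shift, and it needs titanium(II) to bind the alkyne in preference to the trisubstituted allylic carbonate and the allylic ethers, which the much faster alkyne complexation at low temperature should secure.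

Step 14
Reactants: 21 hydroxy lactone
Product: 22 (3E,4S,5R)-4-acetoxy lactone, the acetate of 21
Conditions: Ac2O, pyridine, DMAP (cat.), CH2Cl2, 0 °C
Reagents that add atoms: acetic anhydride, CC(=O)OC(C)=O
Why: DMAP-catalysed acetylation of the only free hydroxyl group installs the C4 acetate without touching the stereocentres.

Step 15
Reactants: 22 acetoxy lactone
Product: 23 CNP0237370.1, the target
Conditions: TBAF, AcOH (1:1), THF, 0 °C → rt
Reagents that add atoms: none
Why: Acetic acid-buffered fluoride should cleave the secondary triethylsilyl ether and the aryl triisopropylsilyl ether without the basic conditions that could harm the allylic acetate or the alkylidene lactone.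

**Compound list**

1 | methyl (E)-3-(4-hydroxyphenyl)prop-2-enoate (methyl p-coumarate) | COC(=O)/C=C/c1ccc(O)cc1 | starting material
2 | methyl (E)-3-[4-(triisopropylsilyloxy)phenyl]prop-2-enoate | COC(=O)/C=C/c1ccc(O[Si](C(C)C)(C(C)C)C(C)C)cc1 | intermediate
3 | (E)-3-[4-(triisopropylsilyloxy)phenyl]prop-2-en-1-ol | OC/C=C/c1ccc(O[Si](C(C)C)(C(C)C)C(C)C)cc1 | intermediate
4 | nerol | CC(C)=CCC/C(C)=C\CO | starting material
5 | neryl chloride | CC(C)=CCC/C(C)=C\CCl | intermediate
6 | neryl (E)-4-(triisopropylsilyloxy)cinnamyl ether | CC(C)=CCC/C(C)=C\COC/C=C/c1ccc(O[Si](C(C)C)(C(C)C)C(C)C)cc1 | intermediate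
7 | (2E,6Z)-8-(cinnamyloxy)-2,6-dimethylocta-2,6-dien-1-ol, aryl OTIPS | OC/C(C)=C/CC/C(C)=C\COC/C=C/c1ccc(O[Si](C(C)C)(C(C)C)C(C)C)cc1 | intermediate
8 | (2E,6Z)-8-(cinnamyloxy)-2,6-dimethylocta-2,6-dienal, aryl OTIPS | O=C/C(C)=C/CC/C(C)=C\COC/C=C/c1ccc(O[Si](C(C)C)(C(C)C)C(C)C)cc1 | intermediate
9 | allenylboronic acid pinacol ester | C=C=CB1OC(C)(C)C(C)(C)O1 | starting material
10 | pinacol borate ester of 11 (not isolated) | C#CC[C@@H](OB1OC(C)(C)C(C)(C)O1)/C(C)=C/CC/C(C)=C\COC/C=C/c1ccc(O[Si](C(C)C)(C(C)C)C(C)C)cc1 | intermediate
11 | (4R,5E,9Z)-homopropargylic alcohol | C#CC[C@@H](O)/C(C)=C/CC/C(C)=C\COC/C=C/c1ccc(O[Si](C(C)C)(C(C)C)C(C)C)cc1 | intermediate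
12 | triethylsilyl ether of 11 | C#CC[C@@H](O[Si](CC)(CC)CC)/C(C)=C/CC/C(C)=C\COC/C=C/c1ccc(O[Si](C(C)C)(C(C)C)C(C)C)cc1 | intermediate
13 | lithium acetylide of 12 (not isolated) | [Li]C#CC[C@@H](O[Si](CC)(CC)CC)/C(C)=C/CC/C(C)=C\COC/C=C/c1ccc(O[Si](C(C)C)(C(C)C)C(C)C)cc1 | intermediate
14 | (5R,6E,10Z)-ynal | O=CC#CC[C@@H](O[Si](CC)(CC)CC)/C(C)=C/CC/C(C)=C\COC/C=C/c1ccc(O[Si](C(C)C)(C(C)C)C(C)C)cc1 | intermediate
15 | prenal | CC(C)=CC=O | starting material
16 | 3-methylbut-2-ene-1,1-diyl diacetate | CC(C)=CC(OC(C)=O)OC(C)=O | intermediate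
17 | (E)-3-methyl-3-(pinacolboryl)but-1-enyl acetate | CC(=O)O/C=C/C(C)(C)B1OC(C)(C)C(C)(C)O1 | intermediate
18 | potassium (E)-3-methyl-3-(pinacolboryl)but-1-en-1-olate (not isolated) | [K+].[O-]/C=C/C(C)(C)B1OC(C)(C)C(C)(C)O1 | intermediate
19 | methyl (E)-3-methyl-3-(pinacolboryl)but-1-enyl carbonate | COC(=O)O/C=C/C(C)(C)B1OC(C)(C)C(C)(C)O1 | intermediate
20 | anti homopropargylic pinacol borate carrying the methyl carbonate (not isolated) | COC(=O)O[C@H](C=C(C)C)[C@@H](OB1OC(C)(C)C(C)(C)O1)C#CC[C@@H](O[Si](CC)(CC)CC)/C(C)=C/CC/C(C)=C\COC/C=C/c1ccc(O[Si](C(C)C)(C(C)C)C(C)C)cc1 | intermediate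
21 | (3E,4S,5R)-4-hydroxy alkylidene lactone, OTES and aryl OTIPS | O[C@H]1/C(=C\C[C@@H](O[Si](CC)(CC)CC)/C(C)=C/CC/C(C)=C\COC/C=C/c2ccc(O[Si](C(C)C)(C(C)C)C(C)C)cc2)C(=O)O[C@@H]1C=C(C)C | intermediate
22 | (3E,4S,5R)-4-acetoxy alkylidene lactone, OTES and aryl OTIPS | CC(=O)O[C@H]1/C(=C\C[C@@H](O[Si](CC)(CC)CC)/C(C)=C/CC/C(C)=C\COC/C=C/c2ccc(O[Si](C(C)C)(C(C)C)C(C)C)cc2)C(=O)O[C@@H]1C=C(C)C | intermediate
23 | CNP0237370.1 | CC(=O)O[C@H]1/C(=C\C[C@@H](O)/C(C)=C/CC/C(C)=C\COC/C=C/c2ccc(O)cc2)C(=O)O[C@@H]1C=C(C)C | target

**Step count**

Total steps: 15. Longest linear sequence: 11 (steps 1, 2, 4, 5, 6, 7, 8, 9, 13, 14, 15).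

**Steps most likely to fail**

Step 13 (Proposed new method). The Grignard reagent may cleave the borate, and the freed alkoxide would then cyclise onto the neighbouring carbonate. The titanium–alkyne complex may lose the propargylic oxygen by β-elimination, or titanium(II) may insert into the allylic carbonate. Facial control in the allylboration may also be incomplete. The fallback uses known chemistry, sets out from 14 and 19 and comes back at 21. The allylboration is run alone and worked up to the isolated anti carbonate alcohol F1. Its hydroxyl group is capped (TMSCl, imidazole) as the trimethylsilyl ether F2. The known Ti(Oi-Pr)4/2 i-PrMgCl acyl substitution of homopropargyl carbonates then gives the O-trimethylsilyl lactone F3, and mild acidic methanolysis on work-up (citric acid, MeOH) returns 21.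

Step 11 (Proposed new method). Boryl-cupration of the hindered trisubstituted alkene may not occur, the alkoxide co-catalyst may attack the acylal, or acetate may fail to turn the copper catalyst over. The fallback uses known chemistry, sets out from 15 and comes back at 17. Cu(I)-catalysed conjugate borylation of prenal (CuCl/DPEphos/NaOt-Bu cat., B2pin2, MeOH, THF) gives 3-methyl-3-(pinacolboryl)butanal F4. Enol acetylation under equilibrating conditions (isopropenyl acetate, cat. TsOH) should favour the E isomer next to the bulky quaternary carbon; after separation this is 17.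

Step 7. Enantiofacial discrimination may be poor, or turnover slow, with the α-branched enal. The fallback sets out from 8 and comes back at 11. Barbier propargylation (Zn, propargyl bromide, THF/aq. NH4Cl) gives the racemic homopropargylic alcohol F5. Buffered Dess–Martin oxidation gives the enone F6, and CBS reduction ((S)-Me-CBS, catecholborane, toluene, −78 °C), with the alkenyl group as the large substituent, should return (R)-11.

**Further compounds**

F1 | step 13 | anti homopropargylic alcohol carrying the methyl carbonate | COC(=O)O[C@H](C=C(C)C)[C@@H](O)C#CC[C@@H](O[Si](CC)(CC)CC)/C(C)=C/CC/C(C)=C\COC/C=C/c1ccc(O[Si](C(C)C)(C(C)C)C(C)C)cc1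
F2 | step 13 | trimethylsilyl ether of F1 | COC(=O)O[C@H](C=C(C)C)[C@@H](O[Si](C)(C)C)C#CC[C@@H](O[Si](CC)(CC)CC)/C(C)=C/CC/C(C)=C\COC/C=C/c1ccc(O[Si](C(C)C)(C(C)C)C(C)C)cc1
F3 | step 13 | O-trimethylsilyl ether of lactone 21 | C[Si](C)(C)O[C@H]1/C(=C\C[C@@H](O[Si](CC)(CC)CC)/C(C)=C/CC/C(C)=C\COC/C=C/c2ccc(O[Si](C(C)C)(C(C)C)C(C)C)cc2)C(=O)O[C@@H]1C=C(C)C
F4 | step 11 | 3-methyl-3-(4,4,5,5-tetramethyl-1,3,2-dioxaborolan-2-yl)butanal | O=CCC(C)(C)B1OC(C)(C)C(C)(C)O1
F5 | step 7 | racemic homopropargylic alcohol (racemate of 11) | C#CCC(O)/C(C)=C/CC/C(C)=C\COC/C=C/c1ccc(O[Si](C(C)C)(C(C)C)C(C)C)cc1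
F6 | step 7 | (5E,9Z)-undeca-5,9-dien-1-yn-4-one analogue of 11 | C#CCC(=O)/C(C)=C/CC/C(C)=C\COC/C=C/c1ccc(O[Si](C(C)C)(C(C)C)C(C)C)cc1
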